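The spring run is this very flask, followed up to 80.0 s, so start from its readings.

- spring: starting material 0.027 M; reagent in the second phase 0.054 M; the very flask that is asked about, followed so far
- flask: starting material 0.027 M; reagent in the second phase 0.0540 M; time 3.0 min; volume of the second phase over the first 1.0

spring run (percent of the starting material charged)

| time / s | target / % | idle adduct / % |
|---|---|---|
| 10.0 | 0.6 | 0 |
| 20.0 | 2.9 | 0.1 |
| 30.0 | 5.7 | 1.7 |
| 50.0 | 14.3 | 5.0 |
| 80.0 | 24.0 | 9.1 |

(readings scatter by 0.5 percentage points)

- target is meant together with its idle adduct
- in the second phase: reagent in the second phase; everything else is in the first
- charges count per volume of the first phase; a concentration in a rate is the amount of a species over the volume of its own phase; every rate counts per litre of the first phase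
- the earlier runs were read with a standard deviation of 0.5 percentage points
- the earlier runs hold the two phases in the same ratio of volumes as the flask asked about

- amber: doubling the amount of reagent in the second phase, all else as stated
- violet: doubling the transfer coefficient of the reagent in the second phase, all else as stated

1. target and idle adduct together at 3.0 min, in percent of the starting material charged
2. the change that raises the amount of target and idle adduct together at 3.0 min, in percent of the starting material charged most ("none" if none brings more than 2 percentage points) (amber / violet / none)
3. amount of target and idle adduct together at 3.0 min, in percent of the starting material charged, after amber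

Read y straight from the target column, since target is meant together with its idle adduct. Go to logarithms: between the last two readings the part not found as y, one minus y, falls by 0.104 min⁻¹ in powers of ten, as read; call this fall per time the decade slope.

Take the main step by itself, pseudo-first-order with this slope held on, and reckon y at 49.1% at 3.0 min. Add the idle adduct: in the reading at 80.0 s it holds 37.9% of y, so reckon each target to take 138% of a reagent. Over the coming stretch this reckons the reagent left at 0.862 of that in the stretch read, which lowers the reckoned y to 46.2%. Add the crossing: drawn back to zero, the line starts at 11.5 s, a lag already inside the readings, so the reckoned y stays as it is.

For violet, reckon 5.73 s saved, worth 0.53 percentage points to 1.1 points. For amber, reckon the decades doubled, which squares one minus y and gives 71.0%, so amber leads in this reckoning.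

The forecast says 60%, amber and 85%, from “The summed product (target + idle adduct) runs 0.6, 3.0, 7.4, 19.3 and 33.1%”. This reckoning differs: it keeps the column, not the sum.

The flask gives 44.6%, amber with 23 points against 3.8 points for violet, and 67.9% after amber; read at 50 s it gives 13.8%, not the forecast's sum of 19.3.

    reagent in the reaction phase ⇌ reagent in the second phase, rate k1*([reagent in the reaction phase] - [reagent in the second phase]/K1) per volume of the first phase (partition coefficient = 0.730, kL = 0.0150 s⁻¹)
    starting material + reagent in the reaction phase → target (k = 0.220 M⁻¹ s⁻¹)
    reagent in the reaction phase + target ⇌ idle adduct, settled at all times (K = 28.0 M⁻¹)
    2 starting material → homo dimer (k = 0.0630 M⁻¹ s⁻¹)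

In this flask, from the reading at 80.0 s on, the decade slope was 0.0824 min⁻¹ on average, against 0.0896 min⁻¹ reckoned. Averaged from the start, the neighbour with c(starting material) 0.011 M shows 0.115 min⁻¹, faster than this flask's 0.0855 min⁻¹. This flask is not at rest at 3.0 min, with 31% of the starting material unbound. At 30.0 min this flask has y at 72.5%, 28 points more, with a slope of 0.0113 min⁻¹ on average over that stretch, starting material at 0.0583%, and homo dimer, each counted as two starting material, at 27.4%.

(The earlier runs and the new flask were computed with made-up constants; scatter was added.)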